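(The earlier runs and the new flask are calculated with constants of no real substance; the scatter is artificial.)

In the west run, the last reading at 120 s shows 25.2% product and 15.0% solid substrate, and the remainder of the charge stands in neither column. The same gap appears in the north-east and south-west runs. We read it as substrate held in solution and call it the hold-up, and at that time it averages 0.0267 M. Substrate counted in product then reads 0.0113 M, 0.0108 M and 0.0116 M in these runs, so the turnover reads as zero order in the solid.

| setting | west | north-east | south-west | beta | eta | delta |
|---|---|---|---|---|---|---|
| solid substrate | 0.045 M | 0.053 M | 0.077 M | 0.040 M | 0.060 M | 0.080 M |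
| remark | run made earlier | run made earlier | run made earlier |  |  |  |
| time |  |  |  | 3.0 min | 3.0 min | 3.0 min |

| run | time / s | product / % | solid substrate / % |
|---|---|---|---|
| west | 12.0 | 1.4 | 45.6 |
| west | 30.0 | 7.4 | 33.9 |
| west | 60.0 | 15.2 | 25.3 |
| west | 90.0 | 20.4 | 20.4 |
| west | 120 | 25.2 | 15.0 |
| north-east | 25.0 | 4.7 | 45.9 |
| north-east | 50.0 | 11.2 | 39.4 |
| north-east | 80.0 | 16.8 | 33.1 |
| north-east | 90.0 | 17.3 | 32.4 |
| north-east | 120 | 20.4 | 28.6 |
| south-west | 12.0 | 0.4 | 67.7 |
| south-west | 30.0 | 4.6 | 61.6 |
| south-west | 60.0 | 9.3 | 56.8 |
| south-west | 90.0 | 11.9 | 53.8 |
| south-west | 120 | 15.1 | 51.0 |

(standard deviation of a reading: 0.5 percentage points)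

- a species is counted by the solid substrate in it: one product counts as two
- at the start none of the solid substrate is in solution
- a reading or a percentage of product counts all its forms, free or not
- the concentration of product that is asked is that of its free form alone
- "hardly changes" means that all values lie within two and a half points (for a concentration: within two and a half percent of the largest)

- [product] (only what is free in solution) at the end for beta, eta, delta, in this order
- how the row runs (rises, then falls / hardly changes / rises all the way / falls all the way / falls, then rises)

Turned round, the question is this: for the row to rise from its low end, beta must lose its solid before the end and then fall behind. Carrying the west run's pace from 60.0 s to 120 s on unslowed gives an upper estimate of the spend, the substrate counted in product, by 3.0 min of 0.0158 M. Adding the hold-up gives 0.0425 M, the floor charge: the charge that covers both hold-up and spend.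

Beta, at 0.040 M, may stand below it by 0.00252 M, while eta's 0.060 M stands above it. That gap is 9.44% of the hold-up. The spend still due once the solid is gone is then the gap itself, and if the pace drops by that share over this stretch, beta falls short by 2.38 × 10⁻⁴ M, which is 1.50% of the spend and less than the two and a half percent allowed. So we expect a flat row, with [product] under an upper estimate of 0.00790 M.

The forecast gives 0.0069 M, 0.007 M and 0.007 M, a row that hardly changes, with values lower than our upper estimate, and says beta “loses its solid only near 160 s”.

The flasks give 0.00677 M, 0.00679 M and 0.00679 M: the row hardly changes.

    2 starting material ⇌ product (K = 11.0 L mol⁻¹, k = 0.130 L mol⁻¹ s⁻¹)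
    crystals ⇌ product, rate k2*(cs2 - [product]) while solid is left; crystals form when [product] > cs2 (solubility = 46.0 mM, k = 0.930 s⁻¹)
    solid substrate ⇌ starting material, rate k3*(cs3 - [starting material]) while solid is left; crystals form when [starting material] > cs3 (solubility = 27.0 mM, k = 0.180 s⁻¹)

With the backward run from product to two starting material left out, the row rises all the way. Beta, charged below the floor by 0.00252 M, holds 0% solid substrate at 3.00 min. Eta's charge less the floor leaves 29.2% of that charge as solid, and eta holds 32.6%.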